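With ring A the ten-membered carbocycle (C1 ketone, C4–C10 stereocentres) and ring B the lactone (C7, C8, O, C12, C11; C13 the exocyclic methylene), the plan rests on disconnecting C7–C11. The key step exploits the C6 hydroxyl vicinal to C7–C11, beside the lactone oxygen on C8: in a trans-C6,C7-epoxide whose C8 oxygen carries a diethylphosphonoacetate, the carbanion opens the epoxide at C7 (5-exo-tet, inversion), closing ring B, setting C7 and unveiling the C6 hydroxyl; formaldehyde then adds C13 in the same flask and gives the target. This fully acylated epoxy-macrocycle is built from 2-C-methyl-D-ribonolactone by asymmetric epoxidation, crotylboration and ring-closing metathesis.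

Key step: step 16

Remark: 2-C-methyl-D-ribono-1,4-lactone and (R)-2-methylbutanoic acid are taken as catalogue compounds; the benzylidene carbon is drawn exo-phenyl and hemiketal 18 as one anomer (both centres are lost later); locants are those of the overview (C2, C3 ring methylenes, C4 methyl-bearing, C5 2-methylbutanoyloxy, C9 angeloyloxy, C10 tertiary carbinol).

Step 1
Reactants: 1 2-C-methyl-D-ribono-1,4-lactone
Product: 2 2,3-O-benzylidene-2-C-methyl-D-ribono-1,4-lactone
Conditions: PhCH(OMe)2, CSA (cat.), MeCN, 50 °C, reduced pressure
Reagents that add atoms: benzaldehyde dimethyl acetal, COC(OC)c1ccccc1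
Why: Acid-catalysed transacetalisation under thermodynamic control should tie the cis-2,3-diol into the cis-fused dioxolane (phenyl exo) and leave the primary hydroxyl free, without touching a skeletal stereocentre.

Step 2
Reactants: 2 2,3-O-benzylidene-2-C-methyl-D-ribono-1,4-lactone
Product: 3 2,3-O-benzylidene-5-O-mesyl-2-C-methyl-D-ribono-1,4-lactone
Conditions: MsCl, Et3N, CH2Cl2, 0 °C
Reagents that add atoms: methanesulfonyl chloride, CS(=O)(=O)Cl
Why: Sulfonylation (mesylation) of the only free hydroxyl, a primary one, should be clean.

Step 3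
Reactants: 3 2,3-O-benzylidene-5-O-mesyl-2-C-methyl-D-ribono-1,4-lactone
Product: 5 2,3-O-benzylidene-2-C-methyl-L-lyxono-1,4-lactone, via potassium 4,5-epoxy carboxylate 4 (not isolated)
Conditions: KOH, H2O, rt; then HCl to pH 3
Reagents that add atoms: potassium hydroxide, [K+].[OH-]
Why: Saponification frees the C8 alkoxide, which closes a terminal epoxide on the mesylate (intramolecular Williamson reaction), and on acidification the carboxylic acid reopens it at C8 by 5-exo attack with inversion (lactonisation), so the D-ribo lactone becomes the L-lyxo lactone and C8 acquires the S configuration of the target.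

Step 4
Reactants: 5 2,3-O-benzylidene-2-C-methyl-L-lyxono-1,4-lactone
Product: 6 lactone aldehyde (C7 formyl)
Conditions: Dess–Martin periodinane, NaHCO3, CH2Cl2, 0 °C to rt
Reagents that add atoms: none
Why: Buffered Dess–Martin oxidation is mild enough to give the epimerisable α-alkoxy aldehyde without loss of the C8 configuration.

Step 5
Reactants: 6 lactone aldehyde (C7 formyl), 7 (triphenylphosphoranylidene)acetaldehyde
Product: 8 (E)-enal (C5 aldehyde and C6=C7)
Conditions: toluene, 60 °C
Reagents that add atoms: (triphenylphosphoranylidene)acetaldehyde 7, O=CC=P(c1ccccc1)(c1ccccc1)c1ccccc1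
Why: Wittig olefination with the stabilised formyl ylide is E-selective and salt-free and adds C6 and C5 in one step.

Step 6
Reactants: 8 (E)-enal
Product: 9 (E)-allylic alcohol (C5 hydroxyl)
Conditions: NaBH4, CeCl3·7H2O, MeOH, −78 °C
Reagents that add atoms: none
Why: Luche reduction should reduce the enal in the 1,2-sense much faster than it attacks the lactone at −78 °C.

Step 7
Reactants: 9 (E)-allylic alcohol
Product: 10 trans-epoxy alcohol (C6 S and C7 R)
Conditions: Ti(Oi-Pr)4, L-(+)-diethyl tartrate, t-BuOOH, 4 Å MS, CH2Cl2, −20 °C
Reagents that add atoms: tert-butyl hydroperoxide, CC(C)(C)OO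
Why: Sharpless asymmetric epoxidation of the primary E-allylic alcohol is reagent-controlled, and the L-(+)-tartrate (the sense that turns (E)-hex-2-en-1-ol into its (2S,3S)-epoxide) should give the trans-epoxide with C6 S and C7 R, which fixes the future C6 carbinol and the carbon to be inverted at C7.

Step 8
Reactants: 10 trans-epoxy alcohol
Product: 11 trans-epoxy aldehyde
Conditions: Dess–Martin periodinane, NaHCO3, CH2Cl2, 0 °C
Reagents that add atoms: none
Why: Buffered Dess–Martin oxidation should give the sensitive α,β-epoxy aldehyde, which is used crude.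

Step 9
Reactants: 11 trans-epoxy aldehyde, 12 (E)-but-2-ene
Product: 14 anti-homoallylic alcohol (C4 R and C5 R), via O-diisopinocampheylborinate 13 (not isolated)
Conditions: 12, KOt-Bu, n-BuLi, THF, −78 to −45 °C; (+)-Ipc2BOMe, then BF3·OEt2, −78 °C; 11, −78 °C; then H2O2, pH 7 buffer, 0 °C
Reagents that add atoms: (E)-crotyldiisopinocampheylborane (formed in the flask from (E)-but-2-ene 12 and (+)-Ipc2BOMe), C/C=C/CB([C@H]1C[C@H]2C[C@@H]([C@@H]1C)C2(C)C)[C@H]1C[C@H]2C[C@@H]([C@@H]1C)C2(C)C
Why: Brown crotylboration through a closed chair transition state, in which the E-crotyl unit gives the 4,5-anti pair and the (−)-α-pinene-derived ligands direct attack to the Re face of the aldehyde under reagent control, should set C5 (R) and C4 (R).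

Step 10
Reactants: 14 anti-homoallylic alcohol, 15 (R)-2-methylbutanoic acid
Product: 16 C5 (R)-2-methylbutanoate of the epoxy lactone
Conditions: DCC, DMAP (cat.), CH2Cl2, 0 °C to rt
Reagents that add atoms: (R)-2-methylbutanoic acid 15, CC[C@@H](C)C(=O)O
Why: Steglich esterification of the secondary alcohol should proceed without epimerising the α-stereocentre of the acid and leaves lactone and epoxide alone.

Step 11
Reactants: 16 C5 (R)-2-methylbutanoate of the epoxy lactone, 17 vinylmagnesium bromide
Product: 18 C1 vinyl hemiketal (lactol)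
Conditions: CH2=CHMgBr (1.2 equiv), THF, −78 °C; then pH 7 buffer
Reagents that add atoms: vinylmagnesium bromide 17, C=C[Mg]Br
Why: Grignard 1,2-addition to the doubly α-oxygenated γ-lactone should stop at the magnesium hemiketal (tetrahedral intermediate stable at −78 °C), while the hindered α-branched ester at C5 and the epoxide are expected to react far more slowly; the product is taken on crude and kept from acid so that its hemiketal hydroxyl cannot open the neighbouring epoxide.

Step 12
Reactants: 18 C1 vinyl hemiketal, 19 diethylphosphonoacetic acid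
Product: 20 acyclic vinyl ketone with C8 diethylphosphonoacetate
Conditions: DCC, DMAP (cat.), CH2Cl2, rt
Reagents that add atoms: diethylphosphonoacetic acid 19, CCOP(=O)(OCC)CC(=O)O
Why: Steglich esterification acting on ring–chain tautomers: the tertiary hemiketal hydroxyl is a poor acyl acceptor, so acylation should drain the equilibrium through the secondary C8 hydroxyl of the open hydroxy enone (Curtin–Hammett situation) and thereby unveil the vinyl ketone.

Step 13
Reactants: 20 acyclic vinyl ketone with C8 diethylphosphonoacetate
Product: 21 ten-membered (Z)-enone (ring A closed)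
Conditions: second-generation Hoveyda–Grubbs catalyst [RuCl2(H2IMes)(=CH–C6H4-2-Oi-Pr)] (10 mol %), toluene (1 mM), 80 °C
Reagents that add atoms: none
Why: Ring-closing metathesis, in which the catalyst should load on the unhindered C3 vinyl group and close onto the vinyl ketone while the cis-dioxolane and the trans-epoxide pre-bend the chain; the geometry of the new C2=C3 bond (Z drawn) is irrelevant because it is hydrogenated next.

Step 14
Reactants: 21 ten-membered (Z)-enone
Product: 22 saturated ring A ketone with free C9 and C10 hydroxyls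
Conditions: H2 (1 atm), Pd(OH)2/C, EtOAc, rt
Reagents that add atoms: none
Why: Heterogeneous hydrogenation should saturate the enone double bond and cleave the benzylidene acetal by benzylic hydrogenolysis in one operation, while the unactivated epoxide, the ketone, the phosphonate and the esters persist under neutral conditions.

Step 15
Reactants: 22 saturated ring A ketone with free C9 and C10 hydroxyls, 23 angelic acid
Product: 24 C9 angelate (key-step precursor)
Conditions: 23, 2,4,6-trichlorobenzoyl chloride, Et3N, toluene, rt; then 22, 75 °C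
Reagents that add atoms: angelic acid 23 (as its 2,4,6-trichlorobenzoic mixed anhydride), C/C=C(/C)C(=O)O
Why: Yamaguchi-type acylation with the preformed mixed anhydride and without DMAP, conditions that avoid Z-to-E isomerisation of the angelate, should acylate the secondary C9 hydroxyl and leave the tertiary C10 hydroxyl free.

Step 16
Reactants: 24 C9 angelate (key-step precursor), 25 formaldehyde
Product: 27 CNP0226386.1, via potassium phosphonolactone carbanion 26 (not isolated)
Conditions: KOt-Bu (1.05 equiv), THF (0.01 M), 0 to 40 °C; then (CH2O)n, 0 °C to rt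
Reagents that add atoms: formaldehyde 25 (as paraformaldehyde), C=O
Why: One equivalent of KOt-Bu converts the phosphonoacetate into its stabilised carbanion (C11), which attacks the epoxide carbon C7 from the side of the C8–O tether in an intramolecular SN2 alkylation, breaking C7–O and closing ring B through the new C7–C11 bond; proton transfer from the acidic α-phosphono lactone to the C6 alkoxide regenerates a phosphonate carbanion, which formaldehyde then converts into the C11=C13 olefin by Horner–Wadsworth–Emmons reaction. The closest known reaction types are the opening of epoxides by phosphonoacetate carbanions to α-phosphono-γ-lactones followed by formaldehyde olefination, and the telescoped intramolecular Michael/olefination route to α-methylene lactones, of which this is the epoxide-alkylation counterpart. Ring B closes in the 5-exo-tet mode (epoxide oxygen exocyclic to the forming ring), preferred over 6-endo attack at C6 because the three-atom O–C12–C11 tether can reach only C7 collinearly with the breaking C–O bond. C7 is set by stereospecific inversion at the epoxide carbon and C6 is carried over unchanged, so both derive from the Sharpless epoxidation, and the cis ring fusion follows from the tether on the C8 oxygen. The step needs the carbanion to alkylate the epoxide and not olefinate the C1 ketone, which the hindered α-quaternary ketone and the late addition of formaldehyde should secure, and it needs the angelate, the C5 ester and the tertiary C10 alcohol to stay untouched, which a single equivalent of base (no free alkoxide after proton transfer) is meant to ensure.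

Compound list
1 | 2-C-methyl-D-ribono-1,4-lactone | O=C1O[C@H](CO)[C@@H](O)[C@@]1(C)O | starting material
2 | 2,3-O-benzylidene-2-C-methyl-D-ribono-1,4-lactone (exo-phenyl) | O=C1O[C@H](CO)[C@H]2O[C@H](c3ccccc3)O[C@@]12C | intermediate
3 | 2,3-O-benzylidene-5-O-mesyl-2-C-methyl-D-ribono-1,4-lactone | O=C1O[C@H](COS(C)(=O)=O)[C@H]2O[C@H](c3ccccc3)O[C@@]12C | intermediate
4 | potassium 4,5-anhydro-2,3-O-benzylidene-2-C-methyl-D-ribonate (not isolated) | [K+].[O-]C(=O)[C@]1(C)O[C@@H](c2ccccc2)O[C@@H]1[C@H]1CO1 | intermediate
5 | 2,3-O-benzylidene-2-C-methyl-L-lyxono-1,4-lactone (C8 S) | O=C1O[C@@H](CO)[C@H]2O[C@H](c3ccccc3)O[C@@]12C | intermediate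
6 | lactone aldehyde (C7 formyl) | O=C1O[C@@H](C=O)[C@H]2O[C@H](c3ccccc3)O[C@@]12C | intermediate
7 | (triphenylphosphoranylidene)acetaldehyde | O=CC=P(c1ccccc1)(c1ccccc1)c1ccccc1 | starting material
8 | (E)-enal (C5 aldehyde, C6=C7) | O=C1O[C@@H](/C=C/C=O)[C@H]2O[C@H](c3ccccc3)O[C@@]12C | intermediate
9 | (E)-allylic alcohol (C5 hydroxyl) | O=C1O[C@@H](/C=C/CO)[C@H]2O[C@H](c3ccccc3)O[C@@]12C | intermediate
10 | trans-epoxy alcohol (C6 S, C7 R) | O=C1O[C@@H]([C@@H]3O[C@H]3CO)[C@H]2O[C@H](c4ccccc4)O[C@@]12C | intermediate
11 | trans-epoxy aldehyde | O=C1O[C@@H]([C@@H]3O[C@H]3C=O)[C@H]2O[C@H](c4ccccc4)O[C@@]12C | intermediate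
12 | (E)-but-2-ene | C/C=C/C | starting material
13 | O-diisopinocampheylborinate of 14 (not isolated) | O=C1O[C@@H]([C@@H]3O[C@H]3[C@H](OB([C@H]5C[C@H]6C[C@@H]([C@@H]5C)C6(C)C)[C@H]5C[C@H]6C[C@@H]([C@@H]5C)C6(C)C)[C@H](C)C=C)[C@H]2O[C@H](c4ccccc4)O[C@@]12C | intermediate
14 | anti-homoallylic alcohol (C4 R, C5 R) | O=C1O[C@@H]([C@@H]3O[C@H]3[C@H](O)[C@H](C)C=C)[C@H]2O[C@H](c4ccccc4)O[C@@]12C | intermediate
15 | (R)-2-methylbutanoic acid | CC[C@@H](C)C(=O)O | starting material
16 | C5 (R)-2-methylbutanoate of the epoxy lactone | O=C1O[C@@H]([C@@H]3O[C@H]3[C@H](OC(=O)[C@H](C)CC)[C@H](C)C=C)[C@H]2O[C@H](c4ccccc4)O[C@@]12C | intermediate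
17 | vinylmagnesium bromide | C=C[Mg]Br | starting material
18 | C1 vinyl hemiketal (lactol, one anomer drawn) | C=C[C@]1(O)O[C@@H]([C@@H]3O[C@H]3[C@H](OC(=O)[C@H](C)CC)[C@H](C)C=C)[C@H]2O[C@H](c4ccccc4)O[C@@]12C | intermediate
19 | diethylphosphonoacetic acid | CCOP(=O)(OCC)CC(=O)O | starting material
20 | acyclic vinyl ketone with C8 diethylphosphonoacetate | C=CC(=O)[C@]1(C)O[C@@H](c2ccccc2)O[C@@H]1[C@@H](OC(=O)CP(=O)(OCC)OCC)[C@@H]3O[C@H]3[C@H](OC(=O)[C@H](C)CC)[C@H](C)C=C | intermediate
21 | ten-membered (Z)-enone, ring A closed | O=C1/C=C\[C@@H](C)[C@@H](OC(=O)[C@H](C)CC)[C@@H]2O[C@H]2[C@H](OC(=O)CP(=O)(OCC)OCC)[C@H]2O[C@H](c3ccccc3)O[C@@]12C | intermediate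
22 | saturated ring A ketone with free C9 and C10 hydroxyls | O=C1CC[C@@H](C)[C@@H](OC(=O)[C@H](C)CC)[C@@H]2O[C@H]2[C@H](OC(=O)CP(=O)(OCC)OCC)[C@@H](O)[C@@]1(C)O | intermediate
23 | angelic acid | C/C=C(/C)C(=O)O | starting material
24 | C9 angelate, key-step precursor | O=C1CC[C@@H](C)[C@@H](OC(=O)[C@H](C)CC)[C@@H]2O[C@H]2[C@H](OC(=O)CP(=O)(OCC)OCC)[C@@H](OC(=O)/C(C)=C\C)[C@@]1(C)O | intermediate
25 | formaldehyde (used as paraformaldehyde) | C=O | starting material
26 | potassium carbanion of the α-diethylphosphono lactone, ring B closed (not isolated) | [K+].CCOP(=O)(OCC)[C-]1C(=O)O[C@H]2[C@@H]1[C@@H](O)[C@H](OC(=O)[C@H](C)CC)[C@H](C)CCC(=O)[C@](C)(O)[C@@H]2OC(=O)/C(C)=C\C | intermediate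
27 | CNP0226386.1 | C=C1C(=O)O[C@H]2[C@@H]1[C@@H](O)[C@H](OC(=O)[C@H](C)CC)[C@H](C)CCC(=O)[C@](C)(O)[C@@H]2OC(=O)/C(C)=C\C | target

Total step count: 16. Longest linear sequence: 16 steps (from 1).

Steps most likely to fail

Step 16. After ring closure the new C6 alkoxide may pull the phosphoryl group from C11 onto oxygen and trigger cyclopropane closure, the carbanion may olefinate the C1 ketone, or the C5 acyl group may migrate to O6. The fallback sets out from 24. Horner–Wadsworth–Emmons reaction of its phosphonoacetate with aqueous formaldehyde and K2CO3 (THF, rt) should give the C8 acrylate of the epoxy-macrocycle F1. PMe3 in t-BuOH at rt then adds to the acrylate, the zwitterionic enolate opens the epoxide at C7 (5-exo-tet, inversion) and, after proton transfer, the phosphine is expelled. This is a Morita–Baylis–Hillman-type epoxide alkylation, known for enone–epoxides, run under neutral conditions with no phosphonate next to the alkoxide. It returns to the route at 27.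

Step 13. Intermolecular metathesis (oligomerisation) may outrun closure of the strained ten-membered ring, or turnover may stall at the hindered enone. The fallback sets out from hemiketal 18, whose anomers interconvert through the hydroxy enone. Metathesis with the same catalyst (CH2Cl2, 40 °C, 1 mM) is run on the cyclic hemiketal, in which the tetrahydrofuran ring holds the C1 vinyl group and the C8 side chain cis as a temporary template, and should give the oxygen-bridged bicyclic hemiketal F2. Acylation with 19 (DCC, DMAP, CH2Cl2) then traps the ring-opened hydroxy enone and returns to the route at 21.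

Step 12. Acylation may occur at the anomeric hemiketal oxygen in place of the C8 hydroxyl, or the hemiketal hydroxyl may open the neighbouring epoxide before it is acylated. The fallback sets out from lactone 16 and avoids the hemiketal. Aminolysis with MeNH(OMe)·HCl and i-PrMgCl (THF, −20 °C) should open the activated lactone selectively to the acyclic C8-hydroxy Weinreb amide F3. Steglich esterification with 19 (DCC, DMAP) gives the Weinreb amide C8 diethylphosphonoacetate F4. CH2=CHMgBr (2.2 equiv, THF, −40 °C; the first equivalent masks the phosphonoacetate as its magnesium enolate) then returns to the route at 20.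

Further compounds
F1 | step 16 | C8 acrylate of the epoxy-macrocycle | O=C1CC[C@@H](C)[C@@H](OC(=O)[C@H](C)CC)[C@@H]2O[C@H]2[C@H](OC(=O)C=C)[C@@H](OC(=O)/C(C)=C\C)[C@@]1(C)O
F2 | step 13 | oxygen-bridged bicyclic hemiketal | O[C@]12/C=C\[C@@H](C)[C@@H](OC(=O)[C@H](C)CC)[C@@H]3O[C@H]3[C@H](O1)[C@H]3O[C@H](c4ccccc4)O[C@@]23C
F3 | step 12 | C8-hydroxy Weinreb amide | CON(C)C(=O)[C@]1(C)O[C@@H](c2ccccc2)O[C@@H]1[C@@H](O)[C@@H]3O[C@H]3[C@H](OC(=O)[C@H](C)CC)[C@H](C)C=C
F4 | step 12 | Weinreb amide C8 diethylphosphonoacetate | CON(C)C(=O)[C@]1(C)O[C@@H](c2ccccc2)O[C@@H]1[C@@H](OC(=O)CP(=O)(OCC)OCC)[C@@H]3O[C@H]3[C@H](OC(=O)[C@H](C)CC)[C@H](C)C=C
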